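**Strategy.** The chain is cut inside the second isoprene unit counted from the naphthoquinone ring, between its methyl-bearing olefinic carbon and the adjoining CH2. The key step exploits this (E)-trisubstituted C(CH3)=CH olefin: a Zweifel olefination unites a C21 homogeranylgeranyl pinacol boronate and an alkenyllithium that carries the masked quinone. One operation forms the C(sp2)–C(sp3) bond by a 1,2-metallate shift and, through anti migration and anti elimination, inverts the olefin geometry, so an easily made (Z)-2-iodoalkene delivers the (E)-olefin. The precursor is a tetracoordinate alkenyl(alkyl)boronate. The quinone travels as a 1,4-dimethoxynaphthalene made from 1,7-dimethylnaphthalene and is released last.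

Key step: step 11

Remark: intermediate 18 is racemic; its SMILES shows one enantiomer with the relative configuration that the anti addition sets.

**Step 1**
Reactants: 1 1,7-dimethylnaphthalene
Product: 2 2,8-dimethylnaphthalene-1,4-dione
Conditions: CrO3, AcOH/H2O, 15 → 40 °C
Reagents that add atoms: chromium trioxide, O=[Cr](=O)=O
Why: Chromic acid oxidation of a methylnaphthalene to its 1,4-quinone; a para-quinone can form only in the ring that carries the 7-methyl group, because C1 of the other ring is blocked by methyl, so the 2,8-dimethyl pattern should follow without a regiochemical choice.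

**Step 2**
Reactants: 2 2,8-dimethylnaphthalene-1,4-dione
Product: 4 1,4-dimethoxy-2,8-dimethylnaphthalene, via 2,8-dimethylnaphthalene-1,4-diol 3 (not isolated)
Conditions: Na2S2O4, Bu4NBr, THF/H2O, rt; then KOH, Me2SO4, 0 °C → rt
Reagents that add atoms: dimethyl sulfate, COS(=O)(=O)OC
Why: Dithionite reduction to the hydroquinone followed by Williamson methylation under phase-transfer conditions (one-pot reductive methylation) should mask the quinone against the organometallic steps.

**Step 3**
Reactants: 4 1,4-dimethoxy-2,8-dimethylnaphthalene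
Product: 5 2-bromo-1,4-dimethoxy-3,5-dimethylnaphthalene
Conditions: N-bromosuccinimide, MeCN, 0 °C → rt, dark
Reagents that add atoms: N-bromosuccinimide, O=C1CCC(=O)N1Br
Why: Electrophilic aromatic bromination should take the only free position of the dimethoxy-substituted ring (ortho to a methoxy group), which is far more activated than the methyl-substituted benzo ring.

**Step 4**
Reactants: 6 geranyl acetate
Product: 7 (2E)-3-methyl-6-oxohex-2-en-1-yl acetate
Conditions: O3 (1 equiv), CH2Cl2, −78 °C; then Me2S, −78 °C → rt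
Reagents that add atoms: ozone, [O-][O+]=O
Why: Selective ozonolysis with reductive work-up should cleave the electron-richer terminal isopropylidene olefin, while the 2,3-olefin is deactivated by the allylic acetate and keeps its (E) geometry.

**Step 5**
Reactants: 7 (2E)-3-methyl-6-oxohex-2-en-1-yl acetate
Product: 8 (2E,6Z)-7-iodo-3-methylocta-2,6-dien-1-yl acetate
Conditions: EtPPh3I, n-BuLi, THF, 0 °C → rt; I2, −78 °C; NaN(SiMe3)2, −20 °C; then 7, −78 °C
Reagents that add atoms: ethyltriphenylphosphonium iodide, CC[P+](c1ccccc1)(c1ccccc1)c1ccccc1.[I-]; iodine, II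
Why: Stork–Zhao-type Wittig olefination, in which the non-stabilised alpha-iodo ylide adds to the aldehyde under kinetic control at low temperature and should place iodine cis to the chain ((Z)-2-iodoalkene), the acetate being left alone because the ylide reacts far faster with the aldehyde.

**Step 6**
Reactants: 8 (2E,6Z)-7-iodo-3-methylocta-2,6-dien-1-yl acetate
Product: 9 (2E,6Z)-7-iodo-3-methylocta-2,6-dien-1-ol
Conditions: K2CO3 (cat.), MeOH, 0 °C → rt
Reagents that add atoms: none
Why: Base-catalysed transesterification (methanolysis) should remove the acetate without touching the alkenyl iodide or either olefin geometry.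

**Step 7**
Reactants: 9 (2E,6Z)-7-iodo-3-methylocta-2,6-dien-1-ol
Product: 10 (2E,6Z)-1-bromo-7-iodo-3-methylocta-2,6-diene
Conditions: PBr3, Et2O, 0 °C
Reagents that add atoms: phosphorus tribromide, BrP(Br)Br
Why: Conversion of a primary allylic alcohol into the bromide through its phosphite ester by SN2 displacement, which at 0 °C should keep the (E)-allylic olefin and leave the alkenyl iodide untouched.

**Step 8**
Reactants: 5 2-bromo-1,4-dimethoxy-3,5-dimethylnaphthalene; 10 (2E,6Z)-1-bromo-7-iodo-3-methylocta-2,6-diene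
Product: 12 2-[(2E,6Z)-7-iodo-3-methylocta-2,6-dien-1-yl]-1,4-dimethoxy-3,5-dimethylnaphthalene, via arylmagnesium bromide 11 (not isolated)
Conditions: 5, Mg, THF, 50 °C, solution decanted from excess Mg; then Li2CuCl4 (5 mol %), 10, THF, −20 → 0 °C
Reagents that add atoms: none
Why: Copper-catalysed allylic substitution of a primary allylic bromide by an aryl Grignard reagent at the alpha carbon with retention of the (E)-olefin; gamma attack would have to build a quaternary carbon next to the doubly ortho-substituted arene, and the alkenyl iodide should be inert to the Grignard reagent at this temperature.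

**Step 9**
Reactants: 13 (2E,6E,10E)-geranylgeraniol
Product: 14 (2E,6E,10E)-1-bromo-3,7,11,15-tetramethylhexadeca-2,6,10,14-tetraene
Conditions: PBr3, Et2O, −10 → 0 °C
Reagents that add atoms: phosphorus tribromide, BrP(Br)Br
Why: SN2 bromination of the primary allylic alcohol through its phosphite ester, which at low temperature should preserve all three (E)-olefins.

**Step 10**
Reactants: 14 (2E,6E,10E)-1-bromo-3,7,11,15-tetramethylhexadeca-2,6,10,14-tetraene
Product: 15 2-[(3E,7E,11E)-4,8,12,16-tetramethylheptadeca-3,7,11,15-tetraen-1-yl]-4,4,5,5-tetramethyl-1,3,2-dioxaborolane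
Conditions: CH2(Bpin)2, NaOt-Bu, THF, rt
Reagents that add atoms: bis(4,4,5,5-tetramethyl-1,3,2-dioxaborolan-2-yl)methane, CC1(C)OB(CB2OC(C)(C)C(C)(C)O2)OC1(C)C
Why: Alkoxide-promoted deborylative alkylation of a geminal bis(boronate), in which tert-butoxide activates one boron to release an alpha-boryl carbanion that displaces the primary allylic bromide by SN2, adding the CH2–B unit in one step without touching the olefin geometry.

**Step 11**
Reactants: 12 2-[(2E,6Z)-7-iodo-3-methylocta-2,6-dien-1-yl]-1,4-dimethoxy-3,5-dimethylnaphthalene; 15 2-[(3E,7E,11E)-4,8,12,16-tetramethylheptadeca-3,7,11,15-tetraen-1-yl]-4,4,5,5-tetramethyl-1,3,2-dioxaborolane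
Product: 19 2-[(2E,6E,10E,14E,18E)-3,7,11,15,19,23-hexamethyltetracosa-2,6,10,14,18,22-hexaen-1-yl]-1,4-dimethoxy-3,5-dimethylnaphthalene, via alkenyllithium 16 (not isolated), via lithium alkenyl(alkyl)boronate complex 17 (not isolated), via beta-iodo boronic ester 18 (not isolated)
Conditions: 12 (1.2 equiv), t-BuLi (2 equiv per 12), Et2O/THF, −78 °C; 15, THF, −78 °C; I2 (1.2 equiv), THF/MeOH, −78 °C; NaOMe, MeOH, −78 °C → rt
Reagents that add atoms: none
Why: Zweifel olefination: iodine–lithium exchange on 12 gives alkenyllithium 16 with retention (lithium cis to the chain CH2), which adds to the boron of 15 to give boronate complex 17; iodine then forms an iodonium ion on the alkenyl group and the primary homoallylic CH2 migrates from boron to the methyl-bearing carbon anti to the opening C–I bond, which makes the new carbon–carbon bond in 18. Methoxide then triggers anti elimination of boron and iodide, and the anti/anti sequence inverts the olefin geometry, so the (Z)-iodoalkene should become the (E)-trisubstituted olefin. The closest known reaction type is the stereoinvertive Zweifel coupling of primary alkyl pinacol boronates with 1-methylalkenyllithiums to trisubstituted alkenes. No ring is closed and no stereocenter remains: the two transient stereocenters of 18 are set by the anti addition and destroyed in the elimination, so the only stereo-element, the olefin geometry, is controlled by the geometry of 12. The step needs chemoselectivity for the boronate-bound alkene over the five other trisubstituted olefins and the dimethoxynaphthalene, which the far higher nucleophilicity of the anionic alkenylboronate toward a near-stoichiometric amount of I2 at −78 °C should secure, and it needs migration of the alkyl group and not of a pinacol oxygen, which the poor migratory aptitude of alkoxy ligands secures.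

**Step 12**
Reactants: 19 2-[(2E,6E,10E,14E,18E)-3,7,11,15,19,23-hexamethyltetracosa-2,6,10,14,18,22-hexaen-1-yl]-1,4-dimethoxy-3,5-dimethylnaphthalene
Product: 20 2-[(2E,6E,10E,14E,18E)-3,7,11,15,19,23-hexamethyltetracosa-2,6,10,14,18,22-hexaen-1-yl]-3,5-dimethylnaphthalene-1,4-dione (target)
Conditions: (NH4)2Ce(NO3)6, MeCN/H2O/CH2Cl2, 0 °C
Reagents that add atoms: water, O
Why: Oxidative demethylation of a 1,4-dimethoxyarene by tetravalent cerium through the arene radical cation and addition of water should give the para-quinone, the isolated trisubstituted olefins not being oxidised under these brief cold conditions.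

**Compound list**

1 | 1,7-dimethylnaphthalene | Cc1ccc2cccc(C)c2c1 | starting material
2 | 2,8-dimethylnaphthalene-1,4-dione | CC1=CC(=O)c2cccc(C)c2C1=O | intermediate
3 | 2,8-dimethylnaphthalene-1,4-diol | Cc1cc(O)c2cccc(C)c2c1O | intermediate
4 | 1,4-dimethoxy-2,8-dimethylnaphthalene | COc1cc(C)c(OC)c2c(C)cccc12 | intermediate
5 | 2-bromo-1,4-dimethoxy-3,5-dimethylnaphthalene | COc1c(Br)c(C)c(OC)c2c(C)cccc12 | intermediate
6 | geranyl acetate, (2E)-3,7-dimethylocta-2,6-dien-1-yl acetate | CC(C)=CCC/C(C)=C/COC(C)=O | starting material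
7 | (2E)-3-methyl-6-oxohex-2-en-1-yl acetate | O=CCC/C(C)=C/COC(C)=O | intermediate
8 | (2E,6Z)-7-iodo-3-methylocta-2,6-dien-1-yl acetate | C/C(I)=C/CC/C(C)=C/COC(C)=O | intermediate
9 | (2E,6Z)-7-iodo-3-methylocta-2,6-dien-1-ol | C/C(I)=C/CC/C(C)=C/CO | intermediate
10 | (2E,6Z)-1-bromo-7-iodo-3-methylocta-2,6-diene | C/C(I)=C/CC/C(C)=C/CBr | intermediate
11 | (1,4-dimethoxy-3,5-dimethylnaphthalen-2-yl)magnesium bromide | COc1c([Mg]Br)c(C)c(OC)c2c(C)cccc12 | intermediate
12 | 2-[(2E,6Z)-7-iodo-3-methylocta-2,6-dien-1-yl]-1,4-dimethoxy-3,5-dimethylnaphthalene | C/C(I)=C/CC/C(C)=C/Cc1c(C)c(OC)c2c(C)cccc2c1OC | intermediate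
13 | (2E,6E,10E)-geranylgeraniol, (2E,6E,10E)-3,7,11,15-tetramethylhexadeca-2,6,10,14-tetraen-1-ol | CC(C)=CCC/C(C)=C/CC/C(C)=C/CC/C(C)=C/CO | starting material
14 | (2E,6E,10E)-1-bromo-3,7,11,15-tetramethylhexadeca-2,6,10,14-tetraene | CC(C)=CCC/C(C)=C/CC/C(C)=C/CC/C(C)=C/CBr | intermediate
15 | 2-[(3E,7E,11E)-4,8,12,16-tetramethylheptadeca-3,7,11,15-tetraen-1-yl]-4,4,5,5-tetramethyl-1,3,2-dioxaborolane | CC(C)=CCC/C(C)=C/CC/C(C)=C/CC/C(C)=C/CCB1OC(C)(C)C(C)(C)O1 | intermediate
16 | alkenyllithium from 12, lithium cis to the chain CH2 | C/C([Li])=C/CC/C(C)=C/Cc1c(C)c(OC)c2c(C)cccc2c1OC | intermediate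
17 | lithium alkenyl(alkyl)(pinacolato)boronate complex | [Li+].C/C(=C/CC/C(C)=C/Cc1c(C)c(OC)c2c(C)cccc2c1OC)[B-]1(CC/C=C(C)/CC/C=C(C)/CC/C=C(C)/CCC=C(C)C)OC(C)(C)C(C)(C)O1 | intermediate
18 | beta-iodo tertiary boronic ester (racemic, one enantiomer drawn) | C[C@@](CC/C=C(C)/CC/C=C(C)/CC/C=C(C)/CCC=C(C)C)(B1OC(C)(C)C(C)(C)O1)[C@H](I)CC/C(C)=C/Cc1c(C)c(OC)c2c(C)cccc2c1OC | intermediate
19 | 2-[(2E,6E,10E,14E,18E)-3,7,11,15,19,23-hexamethyltetracosa-2,6,10,14,18,22-hexaen-1-yl]-1,4-dimethoxy-3,5-dimethylnaphthalene | CC(C)=CCC/C(C)=C/CC/C(C)=C/CC/C(C)=C/CC/C(C)=C/CC/C(C)=C/Cc1c(C)c(OC)c2c(C)cccc2c1OC | intermediate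
20 | 2-[(2E,6E,10E,14E,18E)-3,7,11,15,19,23-hexamethyltetracosa-2,6,10,14,18,22-hexaen-1-yl]-3,5-dimethylnaphthalene-1,4-dione | CC(C)=CCC/C(C)=C/CC/C(C)=C/CC/C(C)=C/CC/C(C)=C/CC/C(C)=C/CC1=C(C)C(=O)c2c(C)cccc2C1=O | target

**Step count.** Total: 12 steps. Longest linear sequence: 7 steps (steps 4, 5, 6, 7, 8, 11, 12).

**Steps most likely to fail**

1. Step 11. Iodine may add to the other trisubstituted olefins (iodo-methoxylation), the anti elimination may not be fully stereospecific, or t-BuLi may deprotonate the doubly activated ArCH2 position. The fallback sets out from 7 and comes back at 19, and joins the same bond by a stereoretentive B-alkyl Suzuki–Miyaura coupling. Aldehyde 7 would be homologated with the Ohira–Bestmann reagent (dimethyl (1-diazo-2-oxopropyl)phosphonate, K2CO3, MeOH), the acetate being cleaved in the same pot, to (2E)-3-methyloct-2-en-7-yn-1-ol F1. Its dianion (n-BuLi, THF, −78 °C) would be C-methylated with MeI to (2E)-3-methylnon-2-en-7-yn-1-ol F2, and PBr3 would give (2E)-1-bromo-3-methylnon-2-en-7-yne F3. Coupling with Grignard reagent 11 (Li2CuCl4 cat., THF) would give 1,4-dimethoxy-3,5-dimethyl-2-[(2E)-3-methylnon-2-en-7-yn-1-yl]naphthalene F4. Syn hydrozirconation with excess Cp2Zr(H)Cl (THF, 50 °C, equilibration to the less hindered methyl-side zirconium isomer) and iodinolysis would give 2-[(2E,6E)-7-iodo-3-methylocta-2,6-dien-1-yl]-1,4-dimethoxy-3,5-dimethylnaphthalene F5. F5 and 15 would then be coupled with retention (Pd(OAc)2, RuPhos, K3PO4, toluene/H2O, 80 °C) to 19.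

2. Step 5. The Z selectivity may erode in the addition step, the ylide may be under- or over-iodinated, or base may cleave the acetate. The fallback sets out from 7 and comes back at 8. Ramirez dibromo-olefination (CBr4, PPh3, CH2Cl2, 0 °C) would give (2E)-7,7-dibromo-3-methylhepta-2,6-dien-1-yl acetate F6. Trans-selective Negishi monomethylation (Me2Zn, Pd(DPEphos)Cl2, THF, 0 °C) would replace the bromine trans to the chain and give (2E,6Z)-7-bromo-3-methylocta-2,6-dien-1-yl acetate F7. Copper-catalysed halogen exchange with retention (CuI, N,N′-dimethylethylenediamine, NaI, dioxane, 110 °C) would give 8.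

3. Step 10. The boryl carbanion may attack the gamma carbon with allylic transposition, the bromide may eliminate, or a second alkylation may occur. The fallback sets out from 14 and comes back at 15. Palladium-catalysed borylation (B2pin2, Pd2(dba)3, AsPh3, toluene, 50 °C) would give the linear allylboronate 2-[(2E,6E,10E)-3,7,11,15-tetramethylhexadeca-2,6,10,14-tetraen-1-yl]-4,4,5,5-tetramethyl-1,3,2-dioxaborolane F8. Matteson homologation (BrCH2Cl, n-BuLi, THF, −78 °C → rt) would insert the CH2 group by 1,2-migration of the allyl group, without transposition, and give 15.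

Further compounds
F1 | step 11 | (2E)-3-methyloct-2-en-7-yn-1-ol | C#CCC/C(C)=C/CO
F2 | step 11 | (2E)-3-methylnon-2-en-7-yn-1-ol | CC#CCC/C(C)=C/CO
F3 | step 11 | (2E)-1-bromo-3-methylnon-2-en-7-yne | CC#CCC/C(C)=C/CBr
F4 | step 11 | 1,4-dimethoxy-3,5-dimethyl-2-[(2E)-3-methylnon-2-en-7-yn-1-yl]naphthalene | CC#CCC/C(C)=C/Cc1c(C)c(OC)c2c(C)cccc2c1OC
F5 | step 11 | 2-[(2E,6E)-7-iodo-3-methylocta-2,6-dien-1-yl]-1,4-dimethoxy-3,5-dimethylnaphthalene | C/C(I)=C\CC/C(C)=C/Cc1c(C)c(OC)c2c(C)cccc2c1OC
F6 | step 5 | (2E)-7,7-dibromo-3-methylhepta-2,6-dien-1-yl acetate | BrC(Br)=CCC/C(C)=C/COC(C)=O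
F7 | step 5 | (2E,6Z)-7-bromo-3-methylocta-2,6-dien-1-yl acetate | C/C(Br)=C/CC/C(C)=C/COC(C)=O
F8 | step 10 | 2-[(2E,6E,10E)-3,7,11,15-tetramethylhexadeca-2,6,10,14-tetraen-1-yl]-4,4,5,5-tetramethyl-1,3,2-dioxaborolane | CC(C)=CCC/C(C)=C/CC/C(C)=C/CC/C(C)=C/CB1OC(C)(C)C(C)(C)O1
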